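# Proposed synthesis of 4-hydroxy-2-(4-hydroxy-2-methoxyphenyl)-6-methoxy-5-(3-methylbut-2-enyl)benzofuran-3-carbaldehyde (24)

## Analysis of the target

The target is a 2-arylbenzofuran. Its furan ring (O1, C2, C3, C3a, C7a) is fused to a benzene ring A that is substituted at every carbon but C7 (4-OH, 5-prenyl, 6-OMe). C3 carries a formyl group and C2 carries ring B, a 4-hydroxy-2-methoxyphenyl group. There is no stereocentre and the prenyl double bond has no geometric isomers, so the problem is one of regiochemistry and of telling four oxygens apart (4-OH from 6-OMe on ring A, 2'-OMe from 4'-OH on ring B). The sensitive groups are the prenyl olefin, which sits ortho to the 4-OH and closes to a chroman under protic acid, the aldehyde, and two oxidisable phenols. The hard region is the crowded run C2–C3–C3a–C4–C5: the biaryl bond C2–C1' is flanked by the formyl group and the 2'-OMe, and the prenyl group lies between two oxygens. Ring A helps in two ways. As long as O4 and O6 carry the same group its phenol precursor is symmetric, and O4 alone is peri to the C3 carbonyl, which allows it to be singled out late. The strategy rests on ring B: it is a resorcinol monomethyl ether whose C1' sits on C2, and C2 is conjugated through C2=C3 with the C3 carbonyl. An ethynyl group on C2 is therefore the vinylogue of an ynoate, and the 2'-OMe/4'-OH pattern is what a 1,1-dimethoxy-3-silyloxydiene leaves on an arene after cycloaddition and loss of one methoxy group.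

## Retrosynthetic reasoning

**Formyl group.** The aldehyde of 24 is taken back to the primary alcohol of triol 23 and from there to the ethyl ester of 22. No skeletal bond is cut. The ester is the better C3 substituent for all earlier chemistry: it survives organometallic reagents, acidifies C2–H, polarises the C2 alkyne and later directs the ether cleavage. An aldehyde would compete as a heterodienophile in the key step.

**O4–CH3.** The free 4-OH of 22 is traced, through the boron intermediate 21, to the methyl ether of 20, and the acetate of 20 to the free phenol of 19. O4–CH3 is the bond to cut because it is the only methyl ether that is peri to the C3 carbonyl and flanked by two ortho substituents. Keeping O4 and O6 identical up to this point is what makes ring A symmetric earlier. The acetate is there so that the boron Lewis acid meets no O–H and liberates no protic acid beside the prenyl group; the hydride of the next step removes it without an extra operation.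

**Ring B (key disconnection).** 19 is cut at C1'–C2' and C5'–C6', which leads through aryl silyl ether 18 and cycloadduct 17 to alkyne 14 and diene 16. A cut at C2–C1' would require joining two ortho-substituted partners and a ring B made separately with its oxygens already differentiated. Growing ring B on a C2 alkyne forms the hindered bond as a slim C(sp2)–C(sp) bond beforehand and lets the diene set OMe at C2' and OH at C4' by mechanism. The forward reaction must bond the CH2 terminus of 16 to the alkyne terminus of 14, and the adduct 17 must aromatise by loss of one acetal methoxy group.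

**Diene.** 16 comes from enone 15 by O-silylation of its methyl ketone enolate (O–Si bond cut).

**C2 substituent.** 14 comes from silyl alkyne 13 (C–Si cut). 13 is cut at C2–C(sp) to iodide 11 and alkyne 12. 11 goes back through the C2-metalated species 10 to benzofuran 9 (C–I cut). C2–H is the most acidic site of 9, lying between O1 and the ester-bearing C3, so no other position competes.

**Furan ring.** 9 is cut at C3–C3a to aryloxyacrylate 8, and 8 at O–C(vinyl) to phenol 6 and ethyl propiolate 7. The three carbons C2, C3 and the ester carbon are exactly those of 7. Because 6 is symmetric, its two ortho C–H bonds are equivalent and the ring closure has no regiochemical choice.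

**Prenyl group.** 6 comes from silyl ether 5, which is cut at the aryl–CH2 bond to aryllithium 4 and prenyl bromide 3. 4 comes from silyl ether 2 and this from phenol 1. Direct C-alkylation of 1 would go ortho to the hydroxyl group. Metalation of 2 instead places the anion between the two methoxy groups, the position that becomes C5.

## Alternatives that were turned down

**Alternative 1:** The target is read as a ring-opened coumestan. The C3 formyl carbon and the 2'-oxygen are tied together as a lactone, and the furan ring is cut at O1–C7a.
- Forward key step: the 3-aryl-4-hydroxycoumarin A1 is closed to coumestan A2 by oxidative C–H etherification (a divalent palladium catalyst with a divalent copper co-oxidant under air). The coumarin 4-oxygen attacks the only free ortho C–H of the ring A aryl group. The lactone is then reduced open, the released 2'-phenol methylated, the primary alcohol oxidised and the two methoxymethyl ethers removed.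
- For: the C2–C1' bond and the C3 carbon are in place before the key step, the site of C–O bond formation is unambiguous, and phenol-type C–H etherification is an established reaction class. On precedent for the key step it is stronger than the chosen plan.
- Against: ring A of A1 is a 1,2,3,4-tetrasubstituted arene with two different oxygen groups flanking the prenyl group. It cannot come from a symmetric phenol such as 6 and needs its own regiocontrolled sequence. Four operations follow the key step, the last an acidic acetal cleavage beside a prenyl group ortho to the freed 4-OH. The prenyl olefin must also pass an aerobic palladium oxidation, a liability the chosen route shares in step 5.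
- Comparison: it is longer and moves the regiochemical problem into the building blocks. The chosen plan draws ring A from symmetric 6 and differentiates the ring B oxygens in the act of ring formation.

**Alternative 2:** The furan ring is cut at C3–C3a and O1–C2. This leads to the O-aryl oxime A4, whose aryloxy part derives from phenol 6 and whose carbon part is the ring B β-ketoester A3.
- Forward key step: trifluoroacetylation of the oxime nitrogen gives the N-acyl ene-hydroxylamine. A [3,3] shift forms C3–C3a at one of the two equivalent ortho positions. Rearomatisation, closure of the phenol oxygen on the iminium carbon and loss of the nitrogen give benzofuran A5, the triisopropylsilyl ether of 19.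
- For: it is the most convergent plan, joining complete rings A and B in one step. It uses the same symmetric phenol, the rearrangement is a known way to 2-arylbenzofuran-3-carboxylates, and the endgame is the one used here. On precedent and convergence it is at least as strong as the chosen strategy.
- Against: the N–O–aryl bond must be made on a phloroglucinol-type phenol, the difficult and oxidation-prone case. The rearrangement releases a strong acid in the presence of the prenyl group and a very electron-rich arene. A3 needs about three steps of its own, so the step count is not lower.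
- Comparison: in its place the chosen strategy offers a ring B whose oxygen pattern is set by the diene without a protecting group, no N–O chemistry on an electron-rich arene, and an intermediate (iodide 11) from which a conventional biaryl coupling remains open.

**Alternative 3:** Ring A is cut at C4–C5 and C6–C7 and grown onto a preformed furan.
- Forward key step: a lithium amide base deprotonates the 5-methyl group of furan diester A6. The anion is acylated by ester A7 (C6–C7), and the resulting ketone enolate closes on the neighbouring ring ester (C4–C5) to give the 4,6-diol A8.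
- For: the prenyl group is built into ring A between the two oxygens with no prenylation step and no regiochemical question. The 4-OH is born free and hydrogen-bonded to the C3 ester, so the 6-OH should be methylated selectively and no ether has to be cleaved next to the prenyl group. On that point it is stronger than the chosen route, which needs step 12.
- Against: the cascade needs the second enolate at C5, the less acidic α-carbon of a ketone whose other α-carbon (C7) is doubly activated, so excess base and a dianion are required. Self-condensation of A7 and attack on either ring ester compete. The tetrasubstituted furan A6 must be assembled first. If the annulation fails there is no ring A and no nearby fallback.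
- Comparison: its key step is no better precedented than the cycloaddition chosen here. The chosen plan reaches its key-step precursor 14 by standard reactions from symmetric 6 and confines the uncertainty to one step that a cross-coupling can replace.

Key step: step 10

## Route

Assumption: 4,4-dimethoxybut-3-en-2-one (15) is bought as such; the target has no stereocentre, and the only stereo-element on the route, the E double bond of 8, is erased in step 5.

Step 1
Reactants: 1 3,5-dimethoxyphenol
Product: 2 (3,5-dimethoxyphenoxy)triisopropylsilane
Conditions: i-Pr3SiCl, imidazole, DMF, 25 °C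
Reagents that add atoms: triisopropylsilyl chloride, CC(C)[Si](Cl)(C(C)C)C(C)C
Why: O-silylation of a phenol; the bulky silyl ether is stable to n-BuLi, is a poor directing group and shields its own ortho positions, which prepares the site selectivity of step 2.

Step 2
Reactants: 2 (3,5-dimethoxyphenoxy)triisopropylsilane; 3 1-bromo-3-methylbut-2-ene (prenyl bromide)
Product: 5 [3,5-dimethoxy-4-(3-methylbut-2-enyl)phenoxy]triisopropylsilane, via the C4 aryllithium 4 (not isolated)
Conditions: n-BuLi, THF, 0 °C to 25 °C; then CuBr·SMe2 (10 mol %), 3, −78 °C to 25 °C
Reagents that add atoms: none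
Why: Directed ortho-metalation: the C–H between the two methoxy groups is the most acidic and is coordinated from both sides, while the positions next to the silyloxy group are blocked; copper-catalysed SN2 allylation of the aryllithium at the primary carbon of 3 should give the linear prenyl arene.

Step 3
Reactants: 5 [3,5-dimethoxy-4-(3-methylbut-2-enyl)phenoxy]triisopropylsilane
Product: 6 3,5-dimethoxy-4-(3-methylbut-2-enyl)phenol
Conditions: n-Bu4NF, AcOH, THF, 0 °C to 25 °C
Reagents that add atoms: none
Why: Fluoride cleavage of an aryl silyl ether under buffered conditions; the freed hydroxyl group is para to the prenyl group, so no chroman can form.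

Step 4
Reactants: 6 3,5-dimethoxy-4-(3-methylbut-2-enyl)phenol; 7 ethyl propiolate
Product: 8 ethyl (E)-3-[3,5-dimethoxy-4-(3-methylbut-2-enyl)phenoxy]prop-2-enoate
Conditions: DABCO (10 mol %), CH2Cl2, 0 °C to 25 °C
Reagents that add atoms: none
Why: Amine-catalysed oxa-Michael addition of a phenol to a propiolate; addition–elimination through the ammonium acrylate should give the E β-aryloxyacrylate, and the geometry is of no consequence for the ring closure.

Step 5
Reactants: 8 ethyl (E)-3-[3,5-dimethoxy-4-(3-methylbut-2-enyl)phenoxy]prop-2-enoate
Product: 9 ethyl 4,6-dimethoxy-5-(3-methylbut-2-enyl)benzofuran-3-carboxylate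
Conditions: Pd(OAc)2 (10 mol %), PPh3 (10 mol %), CF3CO2Ag (2 equiv), benzene, 110 °C, air, sealed tube
Reagents that add atoms: none
Why: Intramolecular oxidative Heck (Fujiwara–Moritani-type) cyclization of a 3-aryloxyacrylate, which forms C3–C3a; the electron-rich arene is palladated at one of its two equivalent ortho C–H bonds, so only one benzofuran can arise, and the silver salt returns zerovalent palladium to the divalent state.

Step 6
Reactants: 9 ethyl 4,6-dimethoxy-5-(3-methylbut-2-enyl)benzofuran-3-carboxylate
Product: 11 ethyl 2-iodo-4,6-dimethoxy-5-(3-methylbut-2-enyl)benzofuran-3-carboxylate, via the C2 arylmagnesium chloride 10 (not isolated)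
Conditions: TMPMgCl·LiCl (1.2 equiv), THF, −40 °C; then I2, −40 °C to 25 °C
Reagents that add atoms: iodine, II
Why: Directed magnesiation with a hindered amide base: C2–H lies between O1 and the ester-bearing C3 and is the most acidic proton, the arylmagnesium tolerates its own ester at low temperature, and iodine traps it faster than it touches the prenyl olefin.

Step 7
Reactants: 11 ethyl 2-iodo-4,6-dimethoxy-5-(3-methylbut-2-enyl)benzofuran-3-carboxylate; 12 ethynyltrimethylsilane
Product: 13 ethyl 4,6-dimethoxy-5-(3-methylbut-2-enyl)-2-[(trimethylsilyl)ethynyl]benzofuran-3-carboxylate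
Conditions: PdCl2(PPh3)2 (3 mol %), CuI (5 mol %), Et3N, THF, 25 °C
Reagents that add atoms: none
Why: Sonogashira coupling; the 2-iodide next to an ester is an activated heteroaryl halide that should undergo oxidative addition at room temperature, and the prenyl olefin is a spectator.

Step 8
Reactants: 13 ethyl 4,6-dimethoxy-5-(3-methylbut-2-enyl)-2-[(trimethylsilyl)ethynyl]benzofuran-3-carboxylate
Product: 14 ethyl 2-ethynyl-4,6-dimethoxy-5-(3-methylbut-2-enyl)benzofuran-3-carboxylate
Conditions: n-Bu4NF, AcOH, THF, 0 °C
Reagents that add atoms: none
Why: Fluoride-induced C(sp)–Si cleavage; buffered, alcohol-free conditions are chosen because carbonate in an alcohol could transesterify the ester or add alkoxide to the electron-poor alkyne.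

Step 9
Reactants: 15 4,4-dimethoxybut-3-en-2-one
Product: 16 1,1-dimethoxy-3-(trimethylsilyloxy)buta-1,3-diene
Conditions: Me3SiCl, Et3N, ZnCl2 (cat.), benzene, 40 °C; filtration and distillation
Reagents that add atoms: chlorotrimethylsilane, C[Si](C)(C)Cl
Why: Silyl enol ether formation by soft enolization; the methyl group carries the only enolizable protons of this vinylogous ester, so O-silylation can give only the 2-silyloxydiene.

Step 10
Reactants: 14 ethyl 2-ethynyl-4,6-dimethoxy-5-(3-methylbut-2-enyl)benzofuran-3-carboxylate; 16 1,1-dimethoxy-3-(trimethylsilyloxy)buta-1,3-diene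
Product: 19 ethyl 2-(4-hydroxy-2-methoxyphenyl)-4,6-dimethoxy-5-(3-methylbut-2-enyl)benzofuran-3-carboxylate, via the cyclohexadiene cycloadduct 17 (not isolated), via the aryl trimethylsilyl ether 18 (not isolated)
Conditions: 16 (3 equiv), toluene, 110 °C, sealed tube; then 1 M HCl, THF, 0 °C
Reagents that add atoms: none
Why: Proposed new method: the ethynyl group of 14 is joined through C2=C3 to the ester carbonyl, so its terminal carbon is the δ-position of a dienyl ester and carries the larger LUMO coefficient; the CH2 terminus of 16, made nucleophilic by both the 3-silyloxy and the 1,1-dimethoxy donors, should bond there first (C5'–C6'), and the ketene acetal carbon then joins the internal alkyne carbon (C1'–C2') in a concerted but strongly asynchronous [4+2] cycloaddition or, at the limit, a Mukaiyama–Michael addition followed by collapse of the allenyl enolate onto the dialkoxycarbenium ion. Ring B is thereby closed as a six-membered carbocycle from four diene carbons and two alkyne carbons (a 6-endo-trig closure in the stepwise limit), giving the 1,4-cyclohexadiene 17. 17 aromatises by loss of one acetal methoxy group as methanol, which leaves OMe at C2' and gives 18, and dilute acid then removes the silyl group to free the C4' phenol. The closest known reaction type is the cycloaddition–aromatisation of 1,1-dialkoxy-3-silyloxybutadienes with propiolates, butynedioates and ynones, which gives 4-hydroxy-2-methoxyaryl carbonyl compounds in this same orientation; new here is that the alkyne is activated only vinylogously. No stereocentre is formed, 17 and 19 being achiral. The step needs regioselectivity (diene CH2 to the alkyne terminus), secured by the polarisation that the C3 ester imposes on the alkyne and by the lower hindrance of the terminal carbon, and chemoselectivity for the alkyne over the tetrasubstituted aromatic C2=C3 bond and the ester carbonyl, secured by sterics and by the aromatic ring that only the alkyne pathway gains. Because the activation is weak, heating in a sealed tube is planned, with high pressure (about 13 kbar, CH2Cl2, 25 °C) as the reserve means of acceleration.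

Step 11
Reactants: 19 ethyl 2-(4-hydroxy-2-methoxyphenyl)-4,6-dimethoxy-5-(3-methylbut-2-enyl)benzofuran-3-carboxylate
Product: 20 ethyl 2-(4-acetoxy-2-methoxyphenyl)-4,6-dimethoxy-5-(3-methylbut-2-enyl)benzofuran-3-carboxylate
Conditions: Ac2O, pyridine, DMAP (cat.), CH2Cl2, 25 °C
Reagents that add atoms: acetic anhydride, CC(=O)OC(C)=O
Why: Acylation of the only free phenol; with no O–H left, BCl3 in step 12 cannot liberate HCl beside the prenyl olefin, and the acetate is removed without an extra operation by the hydride of step 13.

Step 12
Reactants: 20 ethyl 2-(4-acetoxy-2-methoxyphenyl)-4,6-dimethoxy-5-(3-methylbut-2-enyl)benzofuran-3-carboxylate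
Product: 22 ethyl 2-(4-acetoxy-2-methoxyphenyl)-4-hydroxy-6-methoxy-5-(3-methylbut-2-enyl)benzofuran-3-carboxylate, via the chelated aryl dichloroborinate 21 (not isolated)
Conditions: BCl3 (2.5 equiv), CH2Cl2, −78 °C to −20 °C; then cold aq NaHCO3
Reagents that add atoms: none
Why: Carbonyl-directed Lewis acid cleavage of an aryl methyl ether: BCl3 bound to the C3 ester carbonyl reaches only the peri O4, which is also the one methoxy oxygen twisted out of conjugation by two ortho neighbours, and chloride removes the methyl group by SN2; the 6-OMe and 2'-OMe have no carbonyl within reach, and quenching into bicarbonate keeps the freed 4-OH from adding to the prenyl group.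

Step 13
Reactants: 22 ethyl 2-(4-acetoxy-2-methoxyphenyl)-4-hydroxy-6-methoxy-5-(3-methylbut-2-enyl)benzofuran-3-carboxylate
Product: 23 3-(hydroxymethyl)-2-(4-hydroxy-2-methoxyphenyl)-6-methoxy-5-(3-methylbut-2-enyl)benzofuran-4-ol
Conditions: i-Bu2AlH (6 equiv), CH2Cl2, −78 °C to 0 °C; aq potassium sodium tartrate
Reagents that add atoms: none
Why: Hydride reduction of the ester to the primary alcohol with concurrent reductive cleavage of the aryl acetate; the olefin is inert to the hydride, and the neutral tartrate work-up avoids acid that could ionise the electron-rich benzofuranylmethanol.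

Step 14
Reactants: 23 3-(hydroxymethyl)-2-(4-hydroxy-2-methoxyphenyl)-6-methoxy-5-(3-methylbut-2-enyl)benzofuran-4-ol
Product: 24 4-hydroxy-2-(4-hydroxy-2-methoxyphenyl)-6-methoxy-5-(3-methylbut-2-enyl)benzofuran-3-carbaldehyde
Conditions: MnO2 (activated, 15 equiv), EtOAc, 25 °C
Reagents that add atoms: none
Why: Selective MnO2 oxidation of a heteroarylmethyl (benzylic-type) alcohol under neutral heterogeneous conditions; the aldehyde is held by a hydrogen bond to the 4-OH and should not be oxidised further, and phenols and the prenyl olefin are expected to be tolerated.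

## Compound list

1 | 3,5-dimethoxyphenol | COc1cc(O)cc(OC)c1 | starting material
2 | (3,5-dimethoxyphenoxy)triisopropylsilane | COc1cc(O[Si](C(C)C)(C(C)C)C(C)C)cc(OC)c1 | intermediate
3 | 1-bromo-3-methylbut-2-ene (prenyl bromide) | CC(C)=CCBr | starting material
4 | [2,6-dimethoxy-4-(triisopropylsilyloxy)phenyl]lithium (formed in the flask) | [Li]c1c(OC)cc(O[Si](C(C)C)(C(C)C)C(C)C)cc1OC | intermediate
5 | [3,5-dimethoxy-4-(3-methylbut-2-enyl)phenoxy]triisopropylsilane | COc1cc(O[Si](C(C)C)(C(C)C)C(C)C)cc(OC)c1CC=C(C)C | intermediate
6 | 3,5-dimethoxy-4-(3-methylbut-2-enyl)phenol | COc1cc(O)cc(OC)c1CC=C(C)C | intermediate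
7 | ethyl propiolate | C#CC(=O)OCC | starting material
8 | ethyl (E)-3-[3,5-dimethoxy-4-(3-methylbut-2-enyl)phenoxy]prop-2-enoate | CCOC(=O)/C=C/Oc1cc(OC)c(CC=C(C)C)c(OC)c1 | intermediate
9 | ethyl 4,6-dimethoxy-5-(3-methylbut-2-enyl)benzofuran-3-carboxylate | CCOC(=O)c1coc2cc(OC)c(CC=C(C)C)c(OC)c12 | intermediate
10 | [3-(ethoxycarbonyl)-4,6-dimethoxy-5-(3-methylbut-2-enyl)benzofuran-2-yl]magnesium chloride, LiCl complex (formed in the flask) | CCOC(=O)c1c([Mg]Cl)oc2cc(OC)c(CC=C(C)C)c(OC)c12 | intermediate
11 | ethyl 2-iodo-4,6-dimethoxy-5-(3-methylbut-2-enyl)benzofuran-3-carboxylate | CCOC(=O)c1c(I)oc2cc(OC)c(CC=C(C)C)c(OC)c12 | intermediate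
12 | ethynyltrimethylsilane | C#C[Si](C)(C)C | starting material
13 | ethyl 4,6-dimethoxy-5-(3-methylbut-2-enyl)-2-[(trimethylsilyl)ethynyl]benzofuran-3-carboxylate | CCOC(=O)c1c(C#C[Si](C)(C)C)oc2cc(OC)c(CC=C(C)C)c(OC)c12 | intermediate
14 | ethyl 2-ethynyl-4,6-dimethoxy-5-(3-methylbut-2-enyl)benzofuran-3-carboxylate | CCOC(=O)c1c(C#C)oc2cc(OC)c(CC=C(C)C)c(OC)c12 | intermediate
15 | 4,4-dimethoxybut-3-en-2-one | COC(OC)=CC(C)=O | starting material
16 | 1,1-dimethoxy-3-(trimethylsilyloxy)buta-1,3-diene | COC(OC)=CC(=C)O[Si](C)(C)C | intermediate
17 | ethyl 2-[6,6-dimethoxy-4-(trimethylsilyloxy)cyclohexa-1,4-dien-1-yl]-4,6-dimethoxy-5-(3-methylbut-2-enyl)benzofuran-3-carboxylate (formed in the flask) | CCOC(=O)c1c(C2=CCC(O[Si](C)(C)C)=CC2(OC)OC)oc2cc(OC)c(CC=C(C)C)c(OC)c12 | intermediate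
18 | ethyl 4,6-dimethoxy-2-[2-methoxy-4-(trimethylsilyloxy)phenyl]-5-(3-methylbut-2-enyl)benzofuran-3-carboxylate (formed in the flask) | CCOC(=O)c1c(-c2ccc(O[Si](C)(C)C)cc2OC)oc2cc(OC)c(CC=C(C)C)c(OC)c12 | intermediate
19 | ethyl 2-(4-hydroxy-2-methoxyphenyl)-4,6-dimethoxy-5-(3-methylbut-2-enyl)benzofuran-3-carboxylate | CCOC(=O)c1c(-c2ccc(O)cc2OC)oc2cc(OC)c(CC=C(C)C)c(OC)c12 | intermediate
20 | ethyl 2-(4-acetoxy-2-methoxyphenyl)-4,6-dimethoxy-5-(3-methylbut-2-enyl)benzofuran-3-carboxylate | CCOC(=O)c1c(-c2ccc(OC(C)=O)cc2OC)oc2cc(OC)c(CC=C(C)C)c(OC)c12 | intermediate
21 | ethyl 2-(4-acetoxy-2-methoxyphenyl)-4-(dichloroboryloxy)-6-methoxy-5-(3-methylbut-2-enyl)benzofuran-3-carboxylate (formed in the flask) | CCOC(=O)c1c(-c2ccc(OC(C)=O)cc2OC)oc2cc(OC)c(CC=C(C)C)c(OB(Cl)Cl)c12 | intermediate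
22 | ethyl 2-(4-acetoxy-2-methoxyphenyl)-4-hydroxy-6-methoxy-5-(3-methylbut-2-enyl)benzofuran-3-carboxylate | CCOC(=O)c1c(-c2ccc(OC(C)=O)cc2OC)oc2cc(OC)c(CC=C(C)C)c(O)c12 | intermediate
23 | 3-(hydroxymethyl)-2-(4-hydroxy-2-methoxyphenyl)-6-methoxy-5-(3-methylbut-2-enyl)benzofuran-4-ol | OCc1c(-c2ccc(O)cc2OC)oc2cc(OC)c(CC=C(C)C)c(O)c12 | intermediate
24 | 4-hydroxy-2-(4-hydroxy-2-methoxyphenyl)-6-methoxy-5-(3-methylbut-2-enyl)benzofuran-3-carbaldehyde | COc1cc(O)ccc1-c1oc2cc(OC)c(CC=C(C)C)c(O)c2c1C=O | target

## Step count and risk

Total step count: 14. Longest linear sequence: 13 steps (steps 1–8 and 10–14, from 1); step 9 is a one-step side branch that supplies the diene.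

Steps least certain to work:

**Step 10 (key step, proposed new method).** The most likely failure is lack of reactivity. The alkyne is activated only through the furan C2=C3 bond by an ester that is itself a vinylogous carbonate and may be twisted by the peri 4-OMe. Thermal decomposition or oligomerisation of the diene could then outrun the cycloaddition, and forcing conditions could bring in addition across C2=C3. Reversed orientation is the less likely failure. The fallback uses known chemistry and sets out from iodide 11. It is a Suzuki–Miyaura coupling of 11 with the purchased boronate 3-methoxy-4-(4,4,5,5-tetramethyl-1,3,2-dioxaborolan-2-yl)phenol F1 (Pd(dppf)Cl2, K3PO4, dioxane–water, 80 °C). It forms the C2–C1' bond directly and returns to the route at 19, so steps 7–10 are bypassed.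

**Step 5.** The prenyl group is exposed to a divalent palladium catalyst and to the palladium hydride formed in each turnover. Migration of the double bond into conjugation with ring A, or oxidation at the doubly activated benzylic–allylic CH2, may compete with the cyclization. The fallback sets out from phenol 6 and replaces C–H activation by a halide-based Heck reaction. Iodination with N-iodosuccinimide ortho to the hydroxyl group gives 2-iodo-3,5-dimethoxy-4-(3-methylbut-2-enyl)phenol F2. Addition to ethyl propiolate 7 (DABCO) gives ethyl (E)-3-[2-iodo-3,5-dimethoxy-4-(3-methylbut-2-enyl)phenoxy]prop-2-enoate F3. An intramolecular Heck reaction (Pd(OAc)2, PPh3, Et3N, MeCN, 80 °C, zerovalent palladium cycle, no oxidant) closes C3–C3a and returns to the route at 9.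

**Step 12.** The ester is a weaker director than a ketone or aldehyde and the chelate is seven-membered. The cleavage may therefore be slow or touch the wrong ether, and acid released at the quench could close a chroman between the freed 4-OH and the prenyl group. The fallback sets out from 19 and moves the demethylation to the aldehyde stage. i-Bu2AlH reduces 19 to 4-[3-(hydroxymethyl)-4,6-dimethoxy-5-(3-methylbut-2-enyl)benzofuran-2-yl]-3-methoxyphenol F4. MnO2 oxidises this to 2-(4-hydroxy-2-methoxyphenyl)-4,6-dimethoxy-5-(3-methylbut-2-enyl)benzofuran-3-carbaldehyde F5. MgI2·OEt2 in toluene–ether, chelated between the formyl oxygen and O4, then removes the 4-methyl group without protic acid and gives 24 directly. Steps 11–14 are bypassed.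

**Step 2.** Metalation may occur in part next to the silyloxy group, followed by silyl migration to carbon, and the allylation may give some of the branched (SN2') product. The fallback sets out from prenyl bromide 3 and uses 1,3-dimethoxybenzene F6 in place of 1, so that only one doubly activated site exists. Lithiation of F6 with n-BuLi gives (2,6-dimethoxyphenyl)lithium F7, and alkylation with 3 gives 1,3-dimethoxy-2-(3-methylbut-2-enyl)benzene F8. Sterically controlled C–H borylation ([Ir(OMe)(cod)]2, 4,4'-di-tert-butyl-2,2'-bipyridine, bis(pinacolato)diboron) at the only ring position without an ortho neighbour gives 2-[3,5-dimethoxy-4-(3-methylbut-2-enyl)phenyl]-4,4,5,5-tetramethyl-1,3,2-dioxaborolane F9. Oxidation with NaBO3·4H2O in THF–water returns to the route at 6, and steps 1–3 are bypassed.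

## Further compounds

F1 | step 10 | 3-methoxy-4-(4,4,5,5-tetramethyl-1,3,2-dioxaborolan-2-yl)phenol | COc1cc(O)ccc1B1OC(C)(C)C(C)(C)O1
F2 | step 5 | 2-iodo-3,5-dimethoxy-4-(3-methylbut-2-enyl)phenol | COc1cc(O)c(I)c(OC)c1CC=C(C)C
F3 | step 5 | ethyl (E)-3-[2-iodo-3,5-dimethoxy-4-(3-methylbut-2-enyl)phenoxy]prop-2-enoate | CCOC(=O)/C=C/Oc1cc(OC)c(CC=C(C)C)c(OC)c1I
F4 | step 12 | 4-[3-(hydroxymethyl)-4,6-dimethoxy-5-(3-methylbut-2-enyl)benzofuran-2-yl]-3-methoxyphenol | OCc1c(-c2ccc(O)cc2OC)oc2cc(OC)c(CC=C(C)C)c(OC)c12
F5 | step 12 | 2-(4-hydroxy-2-methoxyphenyl)-4,6-dimethoxy-5-(3-methylbut-2-enyl)benzofuran-3-carbaldehyde | O=Cc1c(-c2ccc(O)cc2OC)oc2cc(OC)c(CC=C(C)C)c(OC)c12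
F6 | step 2 | 1,3-dimethoxybenzene | COc1cccc(OC)c1
F7 | step 2 | (2,6-dimethoxyphenyl)lithium | [Li]c1c(OC)cccc1OC
F8 | step 2 | 1,3-dimethoxy-2-(3-methylbut-2-enyl)benzene | COc1cccc(OC)c1CC=C(C)C
F9 | step 2 | 2-[3,5-dimethoxy-4-(3-methylbut-2-enyl)phenyl]-4,4,5,5-tetramethyl-1,3,2-dioxaborolane | COc1cc(B2OC(C)(C)C(C)(C)O2)cc(OC)c1CC=C(C)C
A1 | alternative 1 | 4-hydroxy-3-[4-methoxy-2-(methoxymethoxy)-3-(3-methylbut-2-enyl)phenyl]-7-(methoxymethoxy)chromen-2-one | O=c1oc2cc(OCOC)ccc2c(O)c1-c1ccc(OC)c(CC=C(C)C)c1OCOC
A2 | alternative 1 | 9-methoxy-3,7-bis(methoxymethoxy)-8-(3-methylbut-2-enyl)-6H-benzofuro[3,2-c]chromen-6-one | O=c1oc2cc(OCOC)ccc2c2oc3cc(OC)c(CC=C(C)C)c(OCOC)c3c12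
A3 | alternative 2 | ethyl 3-[2-methoxy-4-(triisopropylsilyloxy)phenyl]-3-oxopropanoate | CCOC(=O)CC(=O)c1ccc(O[Si](C(C)C)(C(C)C)C(C)C)cc1OC
A4 | alternative 2 | ethyl 3-{[3,5-dimethoxy-4-(3-methylbut-2-enyl)phenoxy]imino}-3-[2-methoxy-4-(triisopropylsilyloxy)phenyl]propanoate (either C=N isomer) | CCOC(=O)CC(=NOc1cc(OC)c(CC=C(C)C)c(OC)c1)c1ccc(O[Si](C(C)C)(C(C)C)C(C)C)cc1OC
A5 | alternative 2 | ethyl 4,6-dimethoxy-2-[2-methoxy-4-(triisopropylsilyloxy)phenyl]-5-(3-methylbut-2-enyl)benzofuran-3-carboxylate | CCOC(=O)c1c(-c2ccc(O[Si](C(C)C)(C(C)C)C(C)C)cc2OC)oc2cc(OC)c(CC=C(C)C)c(OC)c12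
A6 | alternative 3 | dimethyl 2-[2-methoxy-4-(triisopropylsilyloxy)phenyl]-5-methylfuran-3,4-dicarboxylate | COC(=O)c1c(C)oc(-c2ccc(O[Si](C(C)C)(C(C)C)C(C)C)cc2OC)c1C(=O)OC
A7 | alternative 3 | methyl 5-methylhex-4-enoate | COC(=O)CCC=C(C)C
A8 | alternative 3 | methyl 4,6-dihydroxy-2-[2-methoxy-4-(triisopropylsilyloxy)phenyl]-5-(3-methylbut-2-enyl)benzofuran-3-carboxylate | COC(=O)c1c(-c2ccc(O[Si](C(C)C)(C(C)C)C(C)C)cc2OC)oc2cc(O)c(CC=C(C)C)c(O)c12
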